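The earlier runs and the new flask stem from a simulated flask on assumed constants; the scatter is artificial.

**The unit.** Percent of the charge per hour is the unit I read these flasks in: Q (monomer) turns into X (monomer in chains), started by E (initiator) and carried by G (growing radical).

| flask | Q | E | remark | time |
|---|---|---|---|---|
| ash | 4.6 mM | 0.11 mM | run made earlier |  |
| oak | 160 mM | 0.11 mM | run made earlier |  |
| midnight | 6.0 mM | 0.11 mM |  | 8.0 h |
| spring | 20 mM | 0.11 mM |  | 8.0 h |
| dawn | 60 mM | 0.11 mM |  | 8.0 h |
| summer | 200 mM | 0.11 mM |  | 8.0 h |

| run | time / h | X / % |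
|---|---|---|
| ash | 0.417 | 0.9 |
| ash | 1.00 | 2.7 |
| ash | 2.50 | 5.9 |
| ash | 6.00 | 14.4 |
| oak | 0.667 | 1.7 |
| oak | 2.00 | 5.4 |
| oak | 4.00 | 10.7 |
| oak | 6.00 | 14.1 |

(scatter of a reading: 0.5 percentage points)

- a species is counted by the Q in it: one Z counts as two
- amounts and yields of X count Z and J too
- given per volume of solution although it is solid: J
- on the list of suspects stand: E -> 2 D; Q + D -> G + X; Q + G -> X + G; 2 G -> L; Q + X <-> Z; J <-> X
- in an amount of X, one Z counts as one X
- "hardly changes" means that all values lie within two and a half points (for a concentration: within two and a half percent of the largest)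

- amount of X at the end, in percent of the Q charged for midnight, spring, dawn, summer, in this order
- how the row runs (falls, then rises / falls all the way / rises, then falls / hardly changes / rises all the way)

**The zero.** The symmetric case, where every charge turns the same fraction per hour, is my zero. I measure from it with f, the pseudo-first-order constant: minus the logarithm of the fraction not yet turned, over the time. At 6.00 h, ash and oak read 14.4 % and 14.1 %, which differ by 0.3 percentage points, less than one scatter, though oak's charge is 34.8 times ash's. I therefore pool them into a mean 14.3 %, with scatter 0.35 points, and get 0.0256 h⁻¹.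

**The bracket.** From above, I carry the mean plus its scatter straight on to 8.0 h, with no slowing: 19.5 %. From below, I take the mean minus its scatter and let each X hold one Q in Z, so that each X formed removes two Q from the free pool: 17.6 %. The width, 1.9 points, is less than two and a half points, so with f held at every charge I commit to a flat row.

**The forecast.** It gives 18.8 %, 18.7 %, 18.4 %, 17.6 %, and says hardly changes: “The reaction is therefore first order in Q, with a radical level set by E alone”. Its top value lies below my upper bound, and its bottom value stands at my lower edge.

**The flask.** The row is 18.3 %, 17.8 %, 17.7 %, 17.6 %: hardly changes. The summer value stands at the lower edge, and the midnight value lies below the upper bound.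

    E → 2 D (k = 6.50 × 10⁻⁶ s⁻¹)
    Q + D → G + X (k = 1.50 × 10⁶ M⁻¹ s⁻¹)
    Q + G → X + G, rate k3*[G]*[Q] (k = 9800 M⁻¹ s⁻¹)
    2 G → L (k = 1.10 × 10⁹ M⁻¹ s⁻¹)
    Q + X ⇌ Z, settled at all times (K = 1700 M⁻¹)
    J ⇌ X, rate k6*(cs6 - [X]) while solid is left; crystals form when [X] > cs6 (solubility = 7.90 mM, k = 0.00160 s⁻¹)

**The carrying step.** In midnight at 8.00 h, the half-life of Q by Q + G → X + G is 27 h, far shorter than the 27 d by Q + D → G + X, and Q + G → X + G uses Q 24 times as fast as Q + D → G + X. Carried to 4.00 h, f gives 9.74 % of the charge as X, and summer, at 33.3 times midnight's charge, stands at 9.98 % at that time, with G at 7.69 × 10⁻⁷ mM, as in midnight at 7.69 × 10⁻⁷ mM.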